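The route rests on cutting the C2–C3 bond of the dihydrofuran ring (O1–C2–C3–C3a–C7a). The C3 carbinol, C2 and the isopropenyl group together form a homoallylic alcohol, which is the retron of a carbonyl allylation with allyl inversion. A catalytic asymmetric intramolecular Nozaki–Hiyama–Kishi reaction therefore closes the ring, sets C2 and C3 (trans), unveils the isopropenyl group and frees the C3 hydroxyl in one operation. The C5 acetyl group needs no protection. The precursor is an open-chain (E)-3-chloro-2-methylprop-1-enyl aryl ether of 5-acetylsalicylaldehyde, made by copper-catalysed O-vinylation. The (Z)-2-(acetoxymethyl)but-2-enoyl group, built from crotonaldehyde, is attached last.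

Key step: step 4

Assumption: the (S,S)-ligand of step 4 is taken to direct the allyl group to the Re face of the formyl group. Should the closure show the opposite sense, the (R,R)-ligand from D-valinol takes its place.

Step 1
Reactants: 1 prop-2-yn-1-ol
Product: 3 (E)-3-iodo-2-methylprop-2-en-1-ol, via dimethylalkenylalane 2 (not isolated)
Conditions: AlMe3 (3 equiv), Cp2ZrCl2 (25 mol %), CH2Cl2, 0 °C to rt; then I2, THF, −30 °C; sat. aq. K2CO3 work-up
Reagents that add atoms: trimethylaluminium, C[Al](C)C; iodine, II
Why: Zirconium-catalysed Negishi carboalumination adds methyl and aluminium syn across the alkyne with aluminium at the terminus, and iododealumination with retention fixes the E geometry (iodine cis to methyl).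

Step 2
Reactants: 3 (E)-3-iodo-2-methylprop-2-en-1-ol; 4 5-acetyl-2-hydroxybenzaldehyde
Product: 5 5-acetyl-2-{[(1E)-3-hydroxy-2-methylprop-1-en-1-yl]oxy}benzaldehyde
Conditions: CuI (10 mol %), N,N-dimethylglycine hydrochloride (30 mol %), Cs2CO3 (2 equiv), 1,4-dioxane, 60 °C, N2
Reagents that add atoms: none
Why: Ullmann-type copper-catalysed O-vinylation of the phenoxide by the alkenyl iodide should proceed with retention of alkene geometry, and the far more acidic phenol outcompetes the allylic hydroxyl as nucleophile.

Step 3
Reactants: 5 5-acetyl-2-{[(1E)-3-hydroxy-2-methylprop-1-en-1-yl]oxy}benzaldehyde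
Product: 7 5-acetyl-2-{[(1E)-3-chloro-2-methylprop-1-en-1-yl]oxy}benzaldehyde, via allylic mesylate 6 (not isolated)
Conditions: MsCl, LiCl, 2,4,6-collidine, DMF, 0 °C; short plug of neutral alumina, used at once
Reagents that add atoms: lithium chloride, [Li+].[Cl-]
Why: Mesylation followed by SN2 chloride displacement in the same flask works under buffered, non-acidic conditions that spare the enol ether and both carbonyl groups, and any allylic isomer formed by ionisation would feed the same allylchromium species in step 4.

Step 4
Reactants: 7 5-acetyl-2-{[(1E)-3-chloro-2-methylprop-1-en-1-yl]oxy}benzaldehyde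
Product: 9 1-[(2R,3S)-3-hydroxy-2-(prop-1-en-2-yl)-2,3-dihydro-1-benzofuran-5-yl]ethanone, via trimethylsilyl ether 8 (not isolated)
Conditions: CrCl2 (10 mol %), 1,8-bis[(4S)-4-isopropyl-4,5-dihydro-1,3-oxazol-2-yl]-3,6-diphenyl-9H-carbazole (12 mol %), iPr2NEt (30 mol %), Mn (2 equiv), Me3SiCl (2 equiv), THF (0.02 M), rt; then Bu4NF, AcOH, THF, 0 °C
Reagents that add atoms: none
Why: Divalent chromium, kept in turnover by Mn, reduces the allylic chloride in two one-electron steps to a ligand-bound γ-aryloxyallylchromium species that settles in the E form (bulky metal terminus trans to the aryloxy group) and adds through its oxygen-bearing γ-carbon to the chromium-bound ortho formyl group in a closed six-membered chair, after which Me3SiCl releases the metal as silyl ether 8 and buffered fluoride unmasks 9. The closest known reaction type is the catalytic asymmetric Nozaki–Hiyama–Kishi allylation, together with the additions of γ-oxygenated allylchromium reagents that give 1,2-diol derivatives and the intramolecular allylchromium closures of halide-tethered aldehydes. The dihydrofuran ring closes 5-exo-trig at the carbonyl carbon with formation of C2–C3, and the allyl inversion pushes the double bond out of the ring so that the isopropenyl group appears in the same event. C3 is controlled by the chiral tridentate carbazole bis(oxazoline) ligand on chromium, which leaves the Re face of the formyl group open and so gives 3S. C2 is controlled by the chair itself: with the E-allyl unit the O1 and C3a ends of the tether are both equatorial, the anti adduct results, and in the ring this is the trans-(2R,3S) arrangement. The step needs aldehyde-over-ketone and γ-over-α selectivity, which are secured by the intrinsic aldehyde preference of organochromium reagents, by the ortho placement that makes the five-ring closure intramolecular at high dilution, and by the cyclic transition state, which cannot deliver the α-carbon (seven-membered ring).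

Step 5
Reactants: 10 (E)-but-2-enal
Product: 11 (Z)-2-iodobut-2-enal
Conditions: I2, K2CO3, 4-dimethylaminopyridine (20 mol %), THF–H2O (1:1), rt
Reagents that add atoms: iodine, II
Why: Amine-catalysed α-iodination of the enal (conjugate addition, iodination of the enolate, elimination, a Baylis–Hillman-type sequence) returns the more stable alkene with formyl trans to methyl, which is the Z-iodide.

Step 6
Reactants: 11 (Z)-2-iodobut-2-enal
Product: 12 (Z)-2-iodobut-2-en-1-ol
Conditions: NaBH4, MeOH, 0 °C
Reagents that add atoms: none
Why: Chemoselective 1,2-hydride reduction of the aldehyde leaves the alkenyl iodide and its geometry untouched.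

Step 7
Reactants: 12 (Z)-2-iodobut-2-en-1-ol
Product: 14 (Z)-2-(hydroxymethyl)but-2-enoic acid, via dilithio alkoxide 13 (not isolated)
Conditions: t-BuLi (3.1 equiv), Et2O, −78 °C; CO2; aq. HCl to pH 2–3
Reagents that add atoms: carbon dioxide, O=C=O
Why: Deprotonation and iodine–lithium exchange give a configurationally stable alkenyllithium, and carboxylation with retention places the carboxyl group cis to the methyl group (Z).

Step 8
Reactants: 14 (Z)-2-(hydroxymethyl)but-2-enoic acid
Product: 15 (Z)-2-(acetoxymethyl)but-2-enoic acid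
Conditions: Ac2O, pyridine, CH2Cl2, 0 °C to rt; aqueous work-up
Reagents that add atoms: acetic anhydride, CC(=O)OC(C)=O
Why: Plain O-acetylation of the primary allylic alcohol, with any mixed anhydride at the carboxyl group hydrolysed in the work-up, does not touch the alkene geometry.

Step 9
Reactants: 9 1-[(2R,3S)-3-hydroxy-2-(prop-1-en-2-yl)-2,3-dihydro-1-benzofuran-5-yl]ethanone; 15 (Z)-2-(acetoxymethyl)but-2-enoic acid
Product: 17 (2R,3S)-5-acetyl-2-(prop-1-en-2-yl)-2,3-dihydro-1-benzofuran-3-yl (Z)-2-(acetoxymethyl)but-2-enoate, via mixed anhydride 16 (not isolated)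
Conditions: 15, 2,4,6-trichlorobenzoyl chloride, Et3N, toluene, 0 °C; then 9, 4-dimethylaminopyridine (0.3 equiv), 0 °C to rt
Reagents that add atoms: none
Why: Yamaguchi esterification acylates the C3 hydroxyl without breaking its C–O bond (3S retained), and low temperature with substoichiometric nucleophilic catalyst should limit Z-to-E isomerisation, allylic displacement of the acetate and dehydration to the benzofuran.

Compound list
1 | prop-2-yn-1-ol | C#CCO | starting material
2 | (E)-[3-(dimethylalumanyloxy)-2-methylprop-1-en-1-yl]dimethylalumane | C[Al](C)/C=C(\C)CO[Al](C)C | intermediate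
3 | (E)-3-iodo-2-methylprop-2-en-1-ol | I/C=C(\C)CO | intermediate
4 | 5-acetyl-2-hydroxybenzaldehyde | CC(=O)c1ccc(O)c(C=O)c1 | starting material
5 | 5-acetyl-2-{[(1E)-3-hydroxy-2-methylprop-1-en-1-yl]oxy}benzaldehyde | CC(=O)c1ccc(O/C=C(\C)CO)c(C=O)c1 | intermediate
6 | (2E)-3-(4-acetyl-2-formylphenoxy)-2-methylprop-2-en-1-yl methanesulfonate | CC(=O)c1ccc(O/C=C(\C)COS(C)(=O)=O)c(C=O)c1 | intermediate
7 | 5-acetyl-2-{[(1E)-3-chloro-2-methylprop-1-en-1-yl]oxy}benzaldehyde | CC(=O)c1ccc(O/C=C(\C)CCl)c(C=O)c1 | intermediate
8 | 1-[(2R,3S)-2-(prop-1-en-2-yl)-3-(trimethylsilyloxy)-2,3-dihydro-1-benzofuran-5-yl]ethanone | C=C(C)[C@H]1Oc2ccc(C(C)=O)cc2[C@@H]1O[Si](C)(C)C | intermediate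
9 | 1-[(2R,3S)-3-hydroxy-2-(prop-1-en-2-yl)-2,3-dihydro-1-benzofuran-5-yl]ethanone (trans) | C=C(C)[C@H]1Oc2ccc(C(C)=O)cc2[C@@H]1O | intermediate
10 | (E)-but-2-enal (crotonaldehyde) | C/C=C/C=O | starting material
11 | (Z)-2-iodobut-2-enal | C/C=C(\I)C=O | intermediate
12 | (Z)-2-iodobut-2-en-1-ol | C/C=C(\I)CO | intermediate
13 | lithium (Z)-2-lithiobut-2-en-1-olate | C/C=C(\[Li])CO[Li] | intermediate
14 | (Z)-2-(hydroxymethyl)but-2-enoic acid | C/C=C(/CO)C(=O)O | intermediate
15 | (Z)-2-(acetoxymethyl)but-2-enoic acid | C/C=C(/COC(C)=O)C(=O)O | intermediate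
16 | (Z)-2-(acetoxymethyl)but-2-enoic 2,4,6-trichlorobenzoic anhydride | C/C=C(/COC(C)=O)C(=O)OC(=O)c1c(Cl)cc(Cl)cc1Cl | intermediate
17 | (2R,3S)-5-acetyl-2-(prop-1-en-2-yl)-2,3-dihydro-1-benzofuran-3-yl (Z)-2-(acetoxymethyl)but-2-enoate (CNP0289095.1) | C=C(C)[C@H]1Oc2ccc(C(C)=O)cc2[C@@H]1OC(=O)/C(=C\C)COC(C)=O | target

Total step count: 9. Longest linear sequence: 5 steps (1, 2, 3, 4, 9; the acid branch 5, 6, 7, 8, 9 is equally long).

Steps most likely to fail

**Step 4 (key step).**
- What may go wrong:
  - insufficient facial discrimination at the formyl group;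
  - leakage through the Z-allyl form or a boat arrangement, with erosion of the trans relationship;
  - reductive pinacol coupling of the electron-poor aldehyde;
  - solvolysis of the chloride before it is reduced.
- Fallback: stereocontrol is moved from the catalyst to a stoichiometric boron auxiliary. Setting out from 7, borylation with bis(diisopropyl D-tartrate glycolato)diboron under Pd2(dba)3 catalysis (toluene, rt) should give the diisopropyl D-tartrate (E)-γ-aryloxyallylboronate F1. This closes on the neighbouring formyl group in the flask through the same closed chair to the cyclic borate F2. The E-allyl unit gives trans, and the D-tartrate series is the one expected to open the Re face. Mild hydrolysis (aq. NaHCO3) comes back to the route at 9.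

**Step 2.**
- What may go wrong:
  - sluggish coupling, because the phenoxide is electron-poor and chelates copper through its ortho formyl group;
  - base-induced aldol condensation between acetyl and formyl groups at the temperature required.
- Fallback: the alkenyl partner is changed from halide to boron and the C–O bond is made oxidatively at room temperature without carbonate base. Setting out from 3, Miyaura borylation (B2pin2, PdCl2(PPh3)2, PPh3, KOPh, toluene, 50 °C) should give (E)-2-methyl-3-(pinacolboryl)prop-2-en-1-ol F3. Chan–Lam coupling of F3 with 4 (Cu(OAc)2, pyridine, 4 Å molecular sieves, air, CH2Cl2, rt) comes back to the route at 5 with retention of geometry.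

**Step 9.**
- What may go wrong:
  - conjugate addition of the nucleophilic catalyst to the activated acyl species, leading to Z-to-E isomerisation or allylic displacement of the acetate;
  - dehydration of 9 to the aromatic benzofuran.
- Fallback: the labile allylic acetate is kept out of the acylation and introduced last.
  - Setting out from 12, silylation (t-BuMe2SiCl, imidazole, DMF) should give the (Z)-iodoalkenyl silyl ether F4.
  - Iodine–lithium exchange (t-BuLi, Et2O, −78 °C) gives the alkenyllithium F5, and carboxylation gives (Z)-2-(silyloxymethyl)but-2-enoic acid F6.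
  - Activation as the trichlorobenzoyl mixed anhydride F7 and reaction with 9 give the silyl-protected ester F8.
  - HF·pyridine (THF, 0 °C) frees the hydroxymethyl ester F9, and acetylation (Ac2O, pyridine, 0 °C) comes back to the route at 17.

Further compounds
F1 | step 4 | diisopropyl (4S,5S)-2-[(2E)-3-(4-acetyl-2-formylphenoxy)-2-methylprop-2-en-1-yl]-1,3,2-dioxaborolane-4,5-dicarboxylate | CC(=O)c1ccc(O/C=C(\C)CB2O[C@H](C(=O)OC(C)C)[C@@H](C(=O)OC(C)C)O2)c(C=O)c1
F2 | step 4 | diisopropyl (4S,5S)-2-{[(2R,3S)-5-acetyl-2-(prop-1-en-2-yl)-2,3-dihydro-1-benzofuran-3-yl]oxy}-1,3,2-dioxaborolane-4,5-dicarboxylate | C=C(C)[C@H]1Oc2ccc(C(C)=O)cc2[C@@H]1OB3O[C@H](C(=O)OC(C)C)[C@@H](C(=O)OC(C)C)O3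
F3 | step 2 | (E)-2-methyl-3-(4,4,5,5-tetramethyl-1,3,2-dioxaborolan-2-yl)prop-2-en-1-ol | OC/C(C)=C/B1OC(C)(C)C(C)(C)O1
F4 | step 9 | (Z)-tert-butyl[(2-iodobut-2-en-1-yl)oxy]dimethylsilane | C/C=C(\I)CO[Si](C)(C)C(C)(C)C
F5 | step 9 | (Z)-{1-[(tert-butyldimethylsilyl)oxy]but-2-en-2-yl}lithium | C/C=C(\[Li])CO[Si](C)(C)C(C)(C)C
F6 | step 9 | (Z)-2-{[(tert-butyldimethylsilyl)oxy]methyl}but-2-enoic acid | C/C=C(/CO[Si](C)(C)C(C)(C)C)C(=O)O
F7 | step 9 | (Z)-2-{[(tert-butyldimethylsilyl)oxy]methyl}but-2-enoic 2,4,6-trichlorobenzoic anhydride | C/C=C(/CO[Si](C)(C)C(C)(C)C)C(=O)OC(=O)c1c(Cl)cc(Cl)cc1Cl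
F8 | step 9 | (2R,3S)-5-acetyl-2-(prop-1-en-2-yl)-2,3-dihydro-1-benzofuran-3-yl (Z)-2-{[(tert-butyldimethylsilyl)oxy]methyl}but-2-enoate | C=C(C)[C@H]1Oc2ccc(C(C)=O)cc2[C@@H]1OC(=O)/C(=C\C)CO[Si](C)(C)C(C)(C)C
F9 | step 9 | (2R,3S)-5-acetyl-2-(prop-1-en-2-yl)-2,3-dihydro-1-benzofuran-3-yl (Z)-2-(hydroxymethyl)but-2-enoate | C=C(C)[C@H]1Oc2ccc(C(C)=O)cc2[C@@H]1OC(=O)/C(=C\C)CO
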